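The route rests on cutting C7–C8 of the cyclohexanone ring C1–C8–C7–C6–C5–C9. C8 is a methyl-bearing quaternary carbon on quaternary C1 and C7 carries a CH2–C unit, so C8 maps onto the Markovnikov radical of a 1,1-disubstituted alkene and C7 onto the β-carbon of an enal. The precursor is a dearomatised acylphloroglucinol with one stereocentre (C1: allyl and hexa-1,5-dien-2-yl) and two identical (E)-4-oxobut-2-enyl arms on C5. Iron-hydride hydrogen-atom transfer then closes the bicyclo[3.3.1]nonane 6-exo, makes the C8 methyl, desymmetrises C5 and sets C5, C7 and C8 at once. Cross-metathesis and a Wittig reaction finish the four prenyl-type chains.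

Key step: step 12

Remark: ring atoms are numbered as in the bicyclic core (C1 bridgehead next to C8, C5 the other bridgehead, C9 the bridging ketone); the enolised triketone is drawn throughout as the C2-keto/C4-enol tautomer, and CIP descriptors refer to that drawing.

Step 1
Reactants: 1 phloroglucinol (benzene-1,3,5-triol)
Product: 2 1,3,5-tris(methoxymethoxy)benzene
Conditions: MOMCl, NaH, DMF, 0 °C to rt
Reagents that add atoms: chloromethyl methyl ether, COCCl
Why: O-alkylation of the phenoxides (Williamson ether synthesis) with the reactive α-chloro ether installs three MOM ethers that later direct ortho-lithiation.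

Step 2
Reactants: 3 2,3-dibromoprop-1-ene; 4 allylmagnesium bromide
Product: 5 2-bromohexa-1,5-diene
Conditions: Et2O, 0 °C to rt
Reagents that add atoms: none
Why: Allylic substitution of the allylic bromide by the allyl Grignard reagent (SN2 and SN2' lead to the same product), while the vinylic C–Br bond does not react.

Step 3
Reactants: 2 1,3,5-tris(methoxymethoxy)benzene; 5 2-bromohexa-1,5-diene
Product: 8 2-(hexa-1,5-dien-2-yl)-1,3,5-tris(methoxymethoxy)benzene, via aryllithium 6 (not isolated), via arylzinc chloride 7 (not isolated)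
Conditions: n-BuLi, THF, 0 °C; ZnCl2, 0 °C to rt; then 5, Pd(OAc)2 (cat.), SPhos, THF, 60 °C
Reagents that add atoms: none
Why: Directed ortho-lithiation between two MOM ethers, transmetalation to zinc and Negishi coupling with the alkenyl bromide, the bulky biarylphosphine supporting coupling of the doubly ortho-substituted arylzinc.

Step 4
Reactants: 9 methyl 3-hydroxybenzoate
Product: 10 methyl 3-(triisopropylsilyloxy)benzoate
Conditions: TIPSCl, imidazole, DMF, rt
Reagents that add atoms: triisopropylsilyl chloride, CC(C)[Si](Cl)(C(C)C)C(C)C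
Why: Silylation of the phenol gives a bulky aryl silyl ether that should survive organolithium, mild acid, zerovalent palladium and Wittig conditions.

Step 5
Reactants: 8 2-(hexa-1,5-dien-2-yl)-1,3,5-tris(methoxymethoxy)benzene; 10 methyl 3-(triisopropylsilyloxy)benzoate
Product: 12 [3-(hexa-1,5-dien-2-yl)-2,4,6-tris(methoxymethoxy)phenyl][3-(triisopropylsilyloxy)phenyl]methanone, via aryllithium 11 (not isolated)
Conditions: n-BuLi, THF, 0 °C; then 10, −78 °C to rt
Reagents that add atoms: none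
Why: Second directed ortho-lithiation at one of the two equivalent positions flanked by MOM ethers, then acylation by the ester; the doubly ortho-substituted diaryl ketone should resist a second addition.

Step 6
Reactants: 12 [3-(hexa-1,5-dien-2-yl)-2,4,6-tris(methoxymethoxy)phenyl][3-(triisopropylsilyloxy)phenyl]methanone
Product: 13 [3-(hexa-1,5-dien-2-yl)-2,4,6-trihydroxyphenyl][3-(triisopropylsilyloxy)phenyl]methanone
Conditions: HCl (cat.), MeOH/THF, 40 °C
Reagents that add atoms: none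
Why: Acid-catalysed transacetalisation removes the three MOM groups; the aryl TIPS ether tolerates mild acid and the doubly ortho-substituted styrene-type alkene is twisted out of conjugation, so its protonation should be slow.

Step 7
Reactants: 14 (E)-4,4-dimethoxybut-2-enal
Product: 15 (E)-4,4-dimethoxybut-2-en-1-ol
Conditions: NaBH4, MeOH, 0 °C
Reagents that add atoms: none
Why: Borohydride 1,2-reduction of the conjugated aldehyde leaves the acetal and the E-alkene untouched.

Step 8
Reactants: 15 (E)-4,4-dimethoxybut-2-en-1-ol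
Product: 16 (E)-4,4-dimethoxybut-2-en-1-yl methyl carbonate
Conditions: ClCO2Me, pyridine, CH2Cl2, 0 °C
Reagents that add atoms: methyl chloroformate, COC(=O)Cl
Why: Acylation of the allylic alcohol gives a carbonate that ionises with zerovalent palladium and releases methoxide as internal base.

Step 9
Reactants: 13 [3-(hexa-1,5-dien-2-yl)-2,4,6-trihydroxyphenyl][3-(triisopropylsilyloxy)phenyl]methanone; 16 (E)-4,4-dimethoxybut-2-en-1-yl methyl carbonate (2.1 equiv)
Product: 18 6,6-bis[(E)-4,4-dimethoxybut-2-en-1-yl]-2-(hexa-1,5-dien-2-yl)-3,5-dihydroxy-4-[3-(triisopropylsilyloxy)benzoyl]cyclohexa-2,4-dien-1-one, via mono-allylated acylphloroglucinol 17 (not isolated)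
Conditions: Pd(PPh3)4 (cat.), THF, 0 °C to rt
Reagents that add atoms: none
Why: Tsuji–Trost C-allylation of the acidic acylphloroglucinol should take place twice at unsubstituted C5 (alkylative dearomatisation as in the lupulone series), because C3 is blocked by the acyl group and C1 is shielded on both faces by the twisted alkenyl group; the soft nucleophile attacks the unsubstituted π-allyl terminus to give the linear E arm, and O-allylation is reversible.

Step 10
Reactants: 18 6,6-bis[(E)-4,4-dimethoxybut-2-en-1-yl]-2-(hexa-1,5-dien-2-yl)-3,5-dihydroxy-4-[3-(triisopropylsilyloxy)benzoyl]cyclohexa-2,4-dien-1-one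
Product: 19 (6S)-6-allyl-4,4-bis[(E)-4,4-dimethoxybut-2-en-1-yl]-6-(hexa-1,5-dien-2-yl)-3-hydroxy-2-[3-(triisopropylsilyloxy)benzoyl]cyclohex-2-ene-1,5-dione
Conditions: allyl methyl carbonate, Pd2(dba)3 (cat.), DACH-phenyl Trost ligand (enantiomer chosen for the C1 configuration), CH2Cl2, −20 °C
Reagents that add atoms: allyl methyl carbonate, C=CCOC(=O)OC
Why: Pd-catalysed asymmetric allylic alkylation (Trost type) of the prochiral stabilised enolate, in which C1 is the only carbon nucleophile left and O-allylation is reversible; the chiral ligand pocket is expected to distinguish the two faces of C1, whose flanks (C2 enol side versus C9/C5 side) differ strongly, and the ligand antipode that leads to 19 would be assigned by a test reaction.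

Step 11
Reactants: 19 (6S)-6-allyl-4,4-bis[(E)-4,4-dimethoxybut-2-en-1-yl]-6-(hexa-1,5-dien-2-yl)-3-hydroxy-2-[3-(triisopropylsilyloxy)benzoyl]cyclohex-2-ene-1,5-dione
Product: 20 (6S)-6-allyl-6-(hexa-1,5-dien-2-yl)-3-hydroxy-4,4-bis[(E)-4-oxobut-2-en-1-yl]-2-[3-(triisopropylsilyloxy)benzoyl]cyclohex-2-ene-1,5-dione
Conditions: 1 M HCl, acetone/H2O, rt
Reagents that add atoms: water, O
Why: Acid hydrolysis of the two dimethyl acetals gives the conjugated E-enals; the quaternary C1 and C5 cannot epimerise and the terminal alkenes are inert to dilute acid.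

Step 12
Reactants: 20 (6S)-6-allyl-6-(hexa-1,5-dien-2-yl)-3-hydroxy-4,4-bis[(E)-4-oxobut-2-en-1-yl]-2-[3-(triisopropylsilyloxy)benzoyl]cyclohex-2-ene-1,5-dione
Product: 21 (1S,5S,7S,8S)-1-allyl-8-(but-3-en-1-yl)-4-hydroxy-8-methyl-5-[(E)-4-oxobut-2-en-1-yl]-7-(2-oxoethyl)-3-[3-(triisopropylsilyloxy)benzoyl]bicyclo[3.3.1]non-3-ene-2,9-dione
Conditions: Fe(acac)3 (0.5 equiv), PhSiH3 (3 equiv), EtOH/THF (0.01 M), 50 °C; 1 M HCl wash
Reagents that add atoms: none
Why: A trivalent-iron hydride (from Fe(acac)3 and PhSiH3) should transfer a hydrogen atom to the terminal CH2 of the 1,1-disubstituted alkene, so that this methylene becomes the C8 methyl and a tertiary C8 radical results; the nucleophilic radical adds to the β-carbon (C7) of the enal arm on its own ring face, and the α-formyl radical is reduced to the enolate and protonated by ethanol. The closest known reaction type is the intramolecular metal-hydride HAT-initiated Giese addition (reductive olefin coupling), a standard way to join hindered quaternary carbons. The closure is 6-exo-trig and forms ring C1–C8–C7–C6–C5–C9 across the C9 ketone with both tethers axial. C5 is set because only the arm cis to C8 can reach (desymmetrisation relayed from C1), C7 by a chair transition state that keeps the enal residue exo, away from the C2–C3–C4 bridge, and C8 by the but-3-enyl chain taking the pseudo-equatorial site while the small methyl takes the pseudo-axial site syn to C6–H. The step needs HAT to prefer the 1,1-disubstituted alkene over the two monosubstituted alkenes and the electron-poor enals, which the substitution pattern should secure, and it needs ring closure to outrun 1,2-acyl shift of the radical onto C9, which the activated, pre-organised acceptor should secure.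

Step 13
Reactants: 21 (1S,5S,7S,8S)-1-allyl-8-(but-3-en-1-yl)-4-hydroxy-8-methyl-5-[(E)-4-oxobut-2-en-1-yl]-7-(2-oxoethyl)-3-[3-(triisopropylsilyloxy)benzoyl]bicyclo[3.3.1]non-3-ene-2,9-dione
Product: 22 (1S,5S,7S,8S)-4-hydroxy-8-methyl-1,5-bis(3-methylbut-2-en-1-yl)-8-(4-methylpent-3-en-1-yl)-7-(2-oxoethyl)-3-[3-(triisopropylsilyloxy)benzoyl]bicyclo[3.3.1]non-3-ene-2,9-dione
Conditions: second-generation Grubbs catalyst RuCl2(=CHPh)(H2IMes)(PCy3) (cat.), 2-methyl-2-butene/CH2Cl2, 40 °C
Reagents that add atoms: 2-methyl-2-butene, CC=C(C)C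
Why: Olefin cross-metathesis with a large excess of 2-methyl-2-butene should cap the C1 allyl and C8 butenyl groups as trisubstituted alkenes and exchange the internal enal C=C of the C5 arm (the elementary step of cross-metathesis with crotonaldehyde, run in the releasing direction and driven by the excess alkene), while the saturated aldehyde on C7 is inert to the ruthenium carbene.

Step 14
Reactants: 22 (1S,5S,7S,8S)-4-hydroxy-8-methyl-1,5-bis(3-methylbut-2-en-1-yl)-8-(4-methylpent-3-en-1-yl)-7-(2-oxoethyl)-3-[3-(triisopropylsilyloxy)benzoyl]bicyclo[3.3.1]non-3-ene-2,9-dione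
Product: 23 (1S,5S,7R,8S)-4-hydroxy-8-methyl-1,5,7-tris(3-methylbut-2-en-1-yl)-8-(4-methylpent-3-en-1-yl)-3-[3-(triisopropylsilyloxy)benzoyl]bicyclo[3.3.1]non-3-ene-2,9-dione
Conditions: i-PrPPh3I, n-BuLi (excess ylide), THF, 0 °C; then 22, −78 to 0 °C
Reagents that add atoms: isopropyltriphenylphosphonium iodide, CC(C)[P+](c1ccccc1)(c1ccccc1)c1ccccc1.[I-]
Why: Wittig olefination of the only aldehyde with the non-stabilised isopropylidene ylide completes the C7 prenyl group; the first equivalent of ylide deprotonates the triketone, whose enolate and the hindered C9 ketone should not react.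

Step 15
Reactants: 23 (1S,5S,7R,8S)-4-hydroxy-8-methyl-1,5,7-tris(3-methylbut-2-en-1-yl)-8-(4-methylpent-3-en-1-yl)-3-[3-(triisopropylsilyloxy)benzoyl]bicyclo[3.3.1]non-3-ene-2,9-dione
Product: 24 (1S,5S,7R,8S)-4-hydroxy-3-(3-hydroxybenzoyl)-8-methyl-1,5,7-tris(3-methylbut-2-en-1-yl)-8-(4-methylpent-3-en-1-yl)bicyclo[3.3.1]non-3-ene-2,9-dione (CNP0406274.2)
Conditions: TBAF, AcOH, THF, 0 °C
Reagents that add atoms: none
Why: Fluoride cleaves the aryl silyl ether (strong Si–F bond), and the buffered conditions should leave the enolised triketone and the four trisubstituted alkenes intact.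

Compound list
1 | phloroglucinol (benzene-1,3,5-triol) | Oc1cc(O)cc(O)c1 | starting material
2 | 1,3,5-tris(methoxymethoxy)benzene | COCOc1cc(OCOC)cc(OCOC)c1 | intermediate
3 | 2,3-dibromoprop-1-ene | C=C(Br)CBr | starting material
4 | allylmagnesium bromide | C=CC[Mg]Br | starting material
5 | 2-bromohexa-1,5-diene | C=CCCC(Br)=C | intermediate
6 | [2,4,6-tris(methoxymethoxy)phenyl]lithium (aryllithium, not isolated) | [Li]c1c(OCOC)cc(OCOC)cc1OCOC | intermediate
7 | [2,4,6-tris(methoxymethoxy)phenyl]zinc chloride (arylzinc chloride, not isolated) | Cl[Zn]c1c(OCOC)cc(OCOC)cc1OCOC | intermediate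
8 | 2-(hexa-1,5-dien-2-yl)-1,3,5-tris(methoxymethoxy)benzene | C=CCCC(=C)c1c(OCOC)cc(OCOC)cc1OCOC | intermediate
9 | methyl 3-hydroxybenzoate | COC(=O)c1cccc(O)c1 | starting material
10 | methyl 3-(triisopropylsilyloxy)benzoate | COC(=O)c1cccc(O[Si](C(C)C)(C(C)C)C(C)C)c1 | intermediate
11 | [3-(hexa-1,5-dien-2-yl)-2,4,6-tris(methoxymethoxy)phenyl]lithium (aryllithium, not isolated) | [Li]c1c(OCOC)cc(OCOC)c(C(=C)CCC=C)c1OCOC | intermediate
12 | [3-(hexa-1,5-dien-2-yl)-2,4,6-tris(methoxymethoxy)phenyl][3-(triisopropylsilyloxy)phenyl]methanone | C=CCCC(=C)c1c(OCOC)cc(OCOC)c(C(=O)c2cccc(O[Si](C(C)C)(C(C)C)C(C)C)c2)c1OCOC | intermediate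
13 | [3-(hexa-1,5-dien-2-yl)-2,4,6-trihydroxyphenyl][3-(triisopropylsilyloxy)phenyl]methanone | C=CCCC(=C)c1c(O)cc(O)c(C(=O)c2cccc(O[Si](C(C)C)(C(C)C)C(C)C)c2)c1O | intermediate
14 | (E)-4,4-dimethoxybut-2-enal (fumaraldehyde mono(dimethyl acetal)) | COC(OC)/C=C/C=O | starting material
15 | (E)-4,4-dimethoxybut-2-en-1-ol | COC(OC)/C=C/CO | intermediate
16 | (E)-4,4-dimethoxybut-2-en-1-yl methyl carbonate | COC(OC)/C=C/COC(=O)OC | intermediate
17 | [3-[(E)-4,4-dimethoxybut-2-en-1-yl]-5-(hexa-1,5-dien-2-yl)-2,4,6-trihydroxyphenyl][3-(triisopropylsilyloxy)phenyl]methanone (mono-allylated acylphloroglucinol, not isolated) | C=CCCC(=C)c1c(O)c(C/C=C/C(OC)OC)c(O)c(C(=O)c2cccc(O[Si](C(C)C)(C(C)C)C(C)C)c2)c1O | intermediate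
18 | 6,6-bis[(E)-4,4-dimethoxybut-2-en-1-yl]-2-(hexa-1,5-dien-2-yl)-3,5-dihydroxy-4-[3-(triisopropylsilyloxy)benzoyl]cyclohexa-2,4-dien-1-one | C=CCCC(=C)C1=C(O)C(C(=O)c2cccc(O[Si](C(C)C)(C(C)C)C(C)C)c2)=C(O)C(C/C=C/C(OC)OC)(C/C=C/C(OC)OC)C1=O | intermediate
19 | (6S)-6-allyl-4,4-bis[(E)-4,4-dimethoxybut-2-en-1-yl]-6-(hexa-1,5-dien-2-yl)-3-hydroxy-2-[3-(triisopropylsilyloxy)benzoyl]cyclohex-2-ene-1,5-dione | C=CCCC(=C)[C@]1(CC=C)C(=O)C(C(=O)c2cccc(O[Si](C(C)C)(C(C)C)C(C)C)c2)=C(O)C(C/C=C/C(OC)OC)(C/C=C/C(OC)OC)C1=O | intermediate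
20 | (6S)-6-allyl-6-(hexa-1,5-dien-2-yl)-3-hydroxy-4,4-bis[(E)-4-oxobut-2-en-1-yl]-2-[3-(triisopropylsilyloxy)benzoyl]cyclohex-2-ene-1,5-dione | C=CCCC(=C)[C@]1(CC=C)C(=O)C(C(=O)c2cccc(O[Si](C(C)C)(C(C)C)C(C)C)c2)=C(O)C(C/C=C/C=O)(C/C=C/C=O)C1=O | intermediate
21 | (1S,5S,7S,8S)-1-allyl-8-(but-3-en-1-yl)-4-hydroxy-8-methyl-5-[(E)-4-oxobut-2-en-1-yl]-7-(2-oxoethyl)-3-[3-(triisopropylsilyloxy)benzoyl]bicyclo[3.3.1]non-3-ene-2,9-dione (C7 side chain exo, C8 methyl axial) | C=CCC[C@@]1(C)[C@H](CC=O)C[C@]2(C/C=C/C=O)C(=O)[C@@]1(CC=C)C(=O)C(C(=O)c1cccc(O[Si](C(C)C)(C(C)C)C(C)C)c1)=C2O | intermediate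
22 | (1S,5S,7S,8S)-4-hydroxy-8-methyl-1,5-bis(3-methylbut-2-en-1-yl)-8-(4-methylpent-3-en-1-yl)-7-(2-oxoethyl)-3-[3-(triisopropylsilyloxy)benzoyl]bicyclo[3.3.1]non-3-ene-2,9-dione | CC(C)=CCC[C@@]1(C)[C@H](CC=O)C[C@]2(CC=C(C)C)C(=O)[C@@]1(CC=C(C)C)C(=O)C(C(=O)c1cccc(O[Si](C(C)C)(C(C)C)C(C)C)c1)=C2O | intermediate
23 | (1S,5S,7R,8S)-4-hydroxy-8-methyl-1,5,7-tris(3-methylbut-2-en-1-yl)-8-(4-methylpent-3-en-1-yl)-3-[3-(triisopropylsilyloxy)benzoyl]bicyclo[3.3.1]non-3-ene-2,9-dione | CC(C)=CCC[C@@]1(C)[C@H](CC=C(C)C)C[C@]2(CC=C(C)C)C(=O)[C@@]1(CC=C(C)C)C(=O)C(C(=O)c1cccc(O[Si](C(C)C)(C(C)C)C(C)C)c1)=C2O | intermediate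
24 | (1S,5S,7R,8S)-4-hydroxy-3-(3-hydroxybenzoyl)-8-methyl-1,5,7-tris(3-methylbut-2-en-1-yl)-8-(4-methylpent-3-en-1-yl)bicyclo[3.3.1]non-3-ene-2,9-dione (CNP0406274.2) | CC(C)=CCC[C@@]1(C)[C@H](CC=C(C)C)C[C@]2(CC=C(C)C)C(=O)[C@@]1(CC=C(C)C)C(=O)C(C(=O)c1cccc(O)c1)=C2O | target

Total step count: 15. Longest linear sequence: 11 steps (steps 1, 3, 5, 6, 9, 10, 11, 12, 13, 14, 15).

Steps most likely to fail

Step 12 (key ring closure). Several processes could divert the step:
- the acidic, chelating triketone may bind the iron and protonate its hydride, so that hydrogen-atom transfer stalls or reduces an enal C=C instead;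
- the C8 radical may undergo 1,2-acyl shift onto C9 (Dowd–Beckwith-type ring expansion) before it closes;
- the radical may close with the butenyl chain axial, giving the C8 epimer.

The fallback takes the acidic triketone out of the radical step by a protecting-group detour. It sets out from 20: titration with TMSCHN2 (toluene/MeOH, 0 °C) should give the methyl enol ether (6S)-6-allyl-6-(hexa-1,5-dien-2-yl)-3-methoxy-4,4-bis[(E)-4-oxobut-2-en-1-yl]-2-[3-(triisopropylsilyloxy)benzoyl]cyclohex-2-ene-1,5-dione F1 (either O-methyl regioisomer serves). This non-acidic substrate would be cyclised by the same HAT-initiated Giese closure, which can then be run colder to disfavour the acyl shift, to the bicyclic methyl enol ether (1S,5S,7S,8S)-1-allyl-8-(but-3-en-1-yl)-4-methoxy-8-methyl-5-[(E)-4-oxobut-2-en-1-yl]-7-(2-oxoethyl)-3-[3-(triisopropylsilyloxy)benzoyl]bicyclo[3.3.1]non-3-ene-2,9-dione F2. Mild hydrolysis of the vinylogous ester (1 M HCl, THF) comes back to the route at 21.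

Step 13 (cross-metathesis). The ruthenium carbene may turn over unproductively on the conjugated C=C of the C5 enal arm, so that this arm is not converted into a prenyl group; the C1 allyl and C8 butenyl groups may also ring-close to a cycloheptene before they are capped. The fallback avoids any enal exchange by differentiating the two C5 substituents from the start. It sets out from 13:
- One equivalent of 16 with Pd(PPh3)4 gives the mono-allylated compound 17, now isolated.
- Allyl methyl carbonate and Pd(PPh3)4 then give racemic 6-allyl-6-[(E)-4,4-dimethoxybut-2-en-1-yl]-2-(hexa-1,5-dien-2-yl)-3,5-dihydroxy-4-[3-(triisopropylsilyloxy)benzoyl]cyclohexa-2,4-dien-1-one F3.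
- The asymmetric allylation of step 10 at C1, followed by chromatographic separation of the C5 epimers, gives (4S,6S)-4,6-diallyl-4-[(E)-4,4-dimethoxybut-2-en-1-yl]-6-(hexa-1,5-dien-2-yl)-3-hydroxy-2-[3-(triisopropylsilyloxy)benzoyl]cyclohex-2-ene-1,5-dione F4, in which the acetal arm is cis to the hexadienyl group.
- Acetal hydrolysis gives the mono-enal (4S,6S)-4,6-diallyl-6-(hexa-1,5-dien-2-yl)-3-hydroxy-4-[(E)-4-oxobut-2-en-1-yl]-2-[3-(triisopropylsilyloxy)benzoyl]cyclohex-2-ene-1,5-dione F5.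
- The ring closure of step 12 gives (1S,5S,7S,8S)-1,5-diallyl-8-(but-3-en-1-yl)-4-hydroxy-8-methyl-7-(2-oxoethyl)-3-[3-(triisopropylsilyloxy)benzoyl]bicyclo[3.3.1]non-3-ene-2,9-dione F6.
- Cross-metathesis of its three terminal alkenes with 2-methyl-2-butene comes back to the route at 22.

Step 10 (asymmetric allylation). Facial discrimination at the crowded prochiral C1 may be poor, and reversible ionisation of the product by zerovalent palladium may erode the enantiomeric purity; C-allylation may also be slow against O-allylation. The fallback replaces asymmetric catalysis by resolution. It sets out from 18: allylation with allyl methyl carbonate and achiral Pd(PPh3)4 gives racemic 6-allyl-4,4-bis[(E)-4,4-dimethoxybut-2-en-1-yl]-6-(hexa-1,5-dien-2-yl)-3-hydroxy-2-[3-(triisopropylsilyloxy)benzoyl]cyclohex-2-ene-1,5-dione F7. Separation of the enantiomers by preparative chromatography on a chiral stationary phase comes back to the route at 19.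

Further compounds
F1 | step 12 | (6S)-6-allyl-6-(hexa-1,5-dien-2-yl)-3-methoxy-4,4-bis[(E)-4-oxobut-2-en-1-yl]-2-[3-(triisopropylsilyloxy)benzoyl]cyclohex-2-ene-1,5-dione | C=CCCC(=C)[C@]1(CC=C)C(=O)C(C(=O)c2cccc(O[Si](C(C)C)(C(C)C)C(C)C)c2)=C(OC)C(C/C=C/C=O)(C/C=C/C=O)C1=O
F2 | step 12 | (1S,5S,7S,8S)-1-allyl-8-(but-3-en-1-yl)-4-methoxy-8-methyl-5-[(E)-4-oxobut-2-en-1-yl]-7-(2-oxoethyl)-3-[3-(triisopropylsilyloxy)benzoyl]bicyclo[3.3.1]non-3-ene-2,9-dione | C=CCC[C@@]1(C)[C@H](CC=O)C[C@]2(C/C=C/C=O)C(=O)[C@@]1(CC=C)C(=O)C(C(=O)c1cccc(O[Si](C(C)C)(C(C)C)C(C)C)c1)=C2OC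
F3 | step 13 | racemic 6-allyl-6-[(E)-4,4-dimethoxybut-2-en-1-yl]-2-(hexa-1,5-dien-2-yl)-3,5-dihydroxy-4-[3-(triisopropylsilyloxy)benzoyl]cyclohexa-2,4-dien-1-one | C=CCCC(=C)C1=C(O)C(C(=O)c2cccc(O[Si](C(C)C)(C(C)C)C(C)C)c2)=C(O)C(CC=C)(C/C=C/C(OC)OC)C1=O
F4 | step 13 | (4S,6S)-4,6-diallyl-4-[(E)-4,4-dimethoxybut-2-en-1-yl]-6-(hexa-1,5-dien-2-yl)-3-hydroxy-2-[3-(triisopropylsilyloxy)benzoyl]cyclohex-2-ene-1,5-dione | C=CCCC(=C)[C@]1(CC=C)C(=O)C(C(=O)c2cccc(O[Si](C(C)C)(C(C)C)C(C)C)c2)=C(O)[C@](CC=C)(C/C=C/C(OC)OC)C1=O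
F5 | step 13 | (4S,6S)-4,6-diallyl-6-(hexa-1,5-dien-2-yl)-3-hydroxy-4-[(E)-4-oxobut-2-en-1-yl]-2-[3-(triisopropylsilyloxy)benzoyl]cyclohex-2-ene-1,5-dione | C=CCCC(=C)[C@]1(CC=C)C(=O)C(C(=O)c2cccc(O[Si](C(C)C)(C(C)C)C(C)C)c2)=C(O)[C@](CC=C)(C/C=C/C=O)C1=O
F6 | step 13 | (1S,5S,7S,8S)-1,5-diallyl-8-(but-3-en-1-yl)-4-hydroxy-8-methyl-7-(2-oxoethyl)-3-[3-(triisopropylsilyloxy)benzoyl]bicyclo[3.3.1]non-3-ene-2,9-dione | C=CCC[C@@]1(C)[C@H](CC=O)C[C@]2(CC=C)C(=O)[C@@]1(CC=C)C(=O)C(C(=O)c1cccc(O[Si](C(C)C)(C(C)C)C(C)C)c1)=C2O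
F7 | step 10 | racemic 6-allyl-4,4-bis[(E)-4,4-dimethoxybut-2-en-1-yl]-6-(hexa-1,5-dien-2-yl)-3-hydroxy-2-[3-(triisopropylsilyloxy)benzoyl]cyclohex-2-ene-1,5-dione | C=CCCC(=C)C1(CC=C)C(=O)C(C(=O)c2cccc(O[Si](C(C)C)(C(C)C)C(C)C)c2)=C(O)C(C/C=C/C(OC)OC)(C/C=C/C(OC)OC)C1=O
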